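Assumption: 4-iodoresorcinol and both enantiomers of N,N-dimethyllactamide are treated as catalogue items. Locants C1–C6 in the text follow the target (C1 = C=O, C6 = carbinol carbon bearing the chain).

## Retrosynthetic overview
1. Target 12 comes from anti (SN2) hydrolysis at allylic C4 of the syn-epoxy ketol 11. This inverts C4 and leaves the C5/C6 oxygens cis.
2. Compound 11 is formally the epoxide of an o-quinol, a species that self-dimerises. It is reached instead from a stable p-quinol surrogate 10 by a Stork–Danheiser 1,3-carbonyl transposition, which moves the C=O next to the carbinol.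
3. Compound 10 comes from face-selective nucleophilic epoxidation of dienone 9. Dienone 9 comes from lactamide-tethered oxidative dearomatisation of the 4-alkylresorcinol ether 8, which sets C6; the auxiliary is shed during the transposition.
4. Compound 8 comes from a Ni-catalysed decarboxylative aryl–alkyl coupling. Oleic acid supplies the C17 chain with its native Z-alkene, so there is no Wittig, no Grignard-to-ketone addition, no RCM and no chiral-pool ring.
5. Rings: the carbocycle is bought as the arene. The dioxanone (step 6) and the oxirane (step 7) are temporary and are both opened in steps 8–9.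

## Forward route

**Step 1**
Reactants: 1, oleic acid
Product: 2, oleic acid N-hydroxyphthalimide (redox-active) ester
Conditions: N-hydroxyphthalimide, DIC, DMAP (cat.), CH2Cl2, rt
Reagents that add atoms: N-hydroxyphthalimide, O=C1c2ccccc2C(=O)N1O
Why: Steglich-type carbodiimide esterification activates the acid for single-electron decarboxylation without touching the Z-alkene, and no stereocentre is formed.

**Step 2**
Reactants: 3, 4-iodoresorcinol
Product: 4, 5-(tert-butyldimethylsilyloxy)-2-iodophenol
Conditions: TBSCl (1.0 equiv), imidazole, CH2Cl2, −20 → 0 °C
Reagents that add atoms: TBSCl, CC(C)(C)[Si](C)(C)Cl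
Why: This is a sterically controlled mono-silylation, because the OH flanked by the large iodine reacts much more slowly, so only the OH para to iodine is capped.

**Step 3**
Reactants: 4; 5, 2-hydroxy-N,N-dimethylpropanamide, using the enantiomer that gives (8aR)-9 in step 6
Product: 6, 2-[5-(TBSO)-2-iodophenoxy]-N,N-dimethylpropanamide
Conditions: PPh3, DIAD, THF, 0 °C → rt
Reagents that add atoms: none beyond the numbered reactants
Why: Mitsunobu etherification of the acidic o-iodophenol is an SN2 process with clean inversion, so the carbinol becomes the aryl ether stereocentre that later serves as a traceless auxiliary.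

**Step 4**
Reactants: 6; 2
Product: 7, 2-{5-(TBSO)-2-[(Z)-heptadec-8-en-1-yl]phenoxy}-N,N-dimethylpropanamide
Conditions: NiBr2·dme (10 mol %), dtbbpy (10 mol %), Zn, DMA, rt
Reagents that add atoms: none beyond the numbered reactants (2 loses CO2 and phthalimide, 6 loses I)
Why: In this Ni-catalysed decarboxylative cross-electrophile coupling, the primary C17 radical released from 2 is captured by aryl–Ni; the C8'=C9' alkene is too remote to cyclise and keeps its Z geometry, and the amide stereocentre is not involved.

**Step 5**
Reactants: 7
Product: 8, 2-{2-[(Z)-heptadec-8-en-1-yl]-5-hydroxyphenoxy}-N,N-dimethylpropanamide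
Conditions: TBAF, AcOH, THF, 0 °C
Reagents that add atoms: none
Why: Fluoride desilylation, buffered so that the α-aryloxy amide cannot epimerise, frees the phenol para to the chain.

**Step 6 (key step, sets C6)**
Reactants: 8
Product: 9, (8aR)-8a-[(Z)-heptadec-8-en-1-yl]-3-methyl-3H-1,4-benzodioxine-2,6(8aH)-dione. This is a cyclohexa-2,5-dienone fused to a 1,4-dioxan-2-one. The lactone O sits on the quaternary carbon (future C6–OH) and the enol-ether O sits on the future C1.
Conditions: PhI(OCOCF3)2 (1.05 equiv), CH2Cl2, −40 → 0 °C; then H2O/NaHCO3; minor diastereomer removed by chromatography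
Reagents that add atoms: water, O (gives the lactone C=O on hydrolysis of the O-alkyl iminium; Me2NH is lost)
Why: In this tether-directed iodine(III) oxidative dearomatisation of a resorcinol ether, the amide oxygen traps the phenoxenium carbon para to OH through a boat-like six-membered transition state whose flagpole site at the new centre is taken by the chain, so the tether methyl must sit bowsprit (also minimising A1,3 strain with NMe2); the tether therefore delivers oxygen to one face, its enantiomeric series being chosen to give the (R)-carbinol carbon, and the phenol is oxidised far faster than the isolated alkene.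

**Step 7 (sets C5, pre-sets C4)**
Reactants: 9
Product: 10, the 7,8-epoxide of 9 (7S,8R,8aR), with the oxirane O cis to the lactone O and anti to the chain
Conditions: t-BuOOH (decane), DBU, CH2Cl2, 0 °C
Reagents that add atoms: tert-butyl hydroperoxide, CC(C)(C)OO
Why: Weitz–Scheffer nucleophilic epoxidation attacks only the plain enone, since the alkoxy-enone is a deactivated vinylogous ester and the chain alkene is electron-rich, and the peroxide adds to the β-carbon syn to the C–O bond and anti to the alkyl chain for both steric and dipole reasons.

**Step 8 (carbonyl transposition, auxiliary release)**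
Reactants: 10
Product: 11, (4R,5R,6R)-4,5-epoxy-6-hydroxy-6-[(Z)-heptadec-8-en-1-yl]cyclohex-2-en-1-one (oxirane cis to the 6-OH)
Conditions: DIBAL-H (4 equiv), CH2Cl2, −78 °C; then 0.5 M aq. H2SO4, THF, 0 °C
Reagents that add atoms: water, O (becomes the new C1 carbonyl oxygen)
Why: This is a Stork–Danheiser transposition in which 1,2-reduction of the vinylogous-ester ketone (with lactone → lactol), followed by acid hydrolysis of the enol ether and loss of the new allylic OH, moves the carbonyl next to the carbinol; the lactol collapses to release lactaldehyde and the free C6–OH, C4/C5/C6 are untouched, and a non-nucleophilic acid avoids halohydrin formation.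

**Step 9**
Reactants: 11
Product: 12, pleiogenone A, (4S,5R,6R)-4,5,6-trihydroxy-6-[(Z)-heptadec-8-en-1-yl]cyclohex-2-en-1-one
Conditions: HClO4 (cat.), THF–H2O (3:1), 0 °C → rt (can be telescoped with step 8)
Reagents that add atoms: water, O
Why: In this acid-catalysed anti (SN2) opening of a γ,δ-epoxy enone, water attacks the allylic γ-carbon C4 rather than C5 (which is neopentyl-like and inductively deactivated) or C2 (α to the C=O), which inverts C4 from R to S and retains C5–O, giving 4,5-trans and 5,6-cis.

## Compound list
1 | oleic acid, (Z)-octadec-9-enoic acid | CCCCCCCC/C=C\CCCCCCCC(=O)O | starting material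
2 | 1,3-dioxoisoindolin-2-yl (Z)-octadec-9-enoate | CCCCCCCC/C=C\CCCCCCCC(=O)ON1C(=O)c2ccccc2C1=O | intermediate
3 | 4-iodoresorcinol | Oc1ccc(I)c(O)c1 | starting material
4 | 5-(tert-butyldimethylsilyloxy)-2-iodophenol | CC(C)(C)[Si](C)(C)Oc1ccc(I)c(O)c1 | intermediate
5 | 2-hydroxy-N,N-dimethylpropanamide (one enantiomer; the auxiliary is drawn without its configuration here and in 6–10) | CC(O)C(=O)N(C)C | starting material
6 | 2-[5-(TBSO)-2-iodophenoxy]-N,N-dimethylpropanamide | CC(Oc1cc(O[Si](C)(C)C(C)(C)C)ccc1I)C(=O)N(C)C | intermediate
7 | 2-{5-(TBSO)-2-[(Z)-heptadec-8-enyl]phenoxy}-N,N-dimethylpropanamide | CC(Oc1cc(O[Si](C)(C)C(C)(C)C)ccc1CCCCCCC/C=C\CCCCCCCC)C(=O)N(C)C | intermediate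
8 | 2-{2-[(Z)-heptadec-8-enyl]-5-hydroxyphenoxy}-N,N-dimethylpropanamide | CC(Oc1cc(O)ccc1CCCCCCC/C=C\CCCCCCCC)C(=O)N(C)C | intermediate
9 | (8aR)-8a-[(Z)-heptadec-8-enyl]-3-methyl-3H-1,4-benzodioxine-2,6(8aH)-dione | CCCCCCCC/C=C\CCCCCCC[C@]12OC(=O)C(C)OC1=CC(=O)C=C2 | intermediate
10 | (7S,8R,8aR)-7,8-epoxide of 9 (oxirane cis to lactone O) | CCCCCCCC/C=C\CCCCCCC[C@]12OC(=O)C(C)OC1=CC(=O)[C@H]3O[C@@H]23 | intermediate
11 | (4R,5R,6R)-4,5-epoxy-6-hydroxy-6-[(Z)-heptadec-8-enyl]cyclohex-2-enone | CCCCCCCC/C=C\CCCCCCC[C@]1(O)C(=O)C=C[C@H]2O[C@@H]12 | intermediate
12 | pleiogenone A | CCCCCCCC/C=C\CCCCCCC[C@]1(O)C(=O)C=C[C@H](O)[C@H]1O | target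

## Summary
Total steps: 9. Longest linear sequence: 8 (3 → 12, steps 2–9); the sequence from oleic acid is 7 steps.

The three steps most likely to fail are listed below, each with a fallback that changes the approach.

1. **Step 6.** The risks are low dr, p-quinone methide formation, ortho trapping, and I(III) attack on the alkene.
   - The two diastereomers are separable in any case.
   - Fallback: drop the tether and the vinylogous ester and reach 11 through a symmetric route.
     - Couple 2 with a 4-iodophenol ether to get the 4-alkylphenol, then oxidise it to the achiral p-quinol.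
     - Treat with H2O2/NaOH to form the meso syn,syn-bis-epoxide.
     - Run a Wharton transposition (N2H4, AcOH) to give the racemic epoxy allylic alcohol.
     - Resolve that alcohol by lipase acylation, then oxidise with MnO2 to 11.
2. **Step 8.** The oxirane may not survive the Al–H and acid treatment, or the ionised intermediate may aromatise.
   - Fallback: reorder the endgame. Open the epoxy-ketone 10 first with acetate (CsOAc/AcOH), which attacks the carbon α to the ketone (future C4) with inversion and gives the same stereochemical outcome.
   - DIBAL-H then cleaves the acetate, lactone and ketone together, and acid delivers 12 directly, so the transposition never has to carry an epoxide.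
3. **Step 9.** Opening could occur at the wrong site, or acid could dehydrate the triol to phenolic products.
   - Fallback: replace free hydrolysis with a chelation-directed opening. Ti(OiPr)4/PhCO2H acts on the 2,3-epoxy alcohol motif of 11, with titanium bound to the C6–OH, and delivers benzoate to the distal carbon C4 with inversion.
   - The benzoate is then removed enzymatically or with mild K2CO3/MeOH.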